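L was the catalyst, and I wanted to know how fast it gave out J against how fast Z took J away again.

| setting | spring | dawn | dusk |
|---|---|---|---|
| Z | 0.30 M (fed, over 1.50 h) | 0.30 M | 0.30 M |
| L | 10 mol% | 10 mol% | 10 mol% |
| time | 3.0 h | 3.0 h |  |
| remark | all but Z at the start; Z goes in evenly over 1.50 h, the run ends at 3.0 h | everything together in a closed stirred flask, run for 3.0 h | a single well-mixed tank run continuously and read at steady state, 3.0 h in it on average |

- the set-up with the highest amount of J at the outlet or at the end, in percent of the Z put in ("none" if the first two lie within 2 percentage points) (spring / dawn / dusk / none)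
- amount of J at the outlet or at the end, in percent of the Z put in, spring
- amount of J at the outlet or at the end, in percent of the Z put in, dawn
- amount of J at the outlet or at the end, in percent of the Z put in, dusk

- in percentages every species weighs as the Z in it: one Z.J counts as two
- for J the L.J is counted in
- the stated concentrations are those of everything mixed, before any reaction; amounts are the same in each set-up
- the feed brings no volume worth counting
- run time (spring): 3.0 h

    Z + L ⇌ Z.L (K1 = 22 M⁻¹, k1 = 16 M⁻¹ h⁻¹)
    Z.L → L + J (k2 = 3.6 h⁻¹)
    Z + J → Z.J (k3 = 1.3 M⁻¹ h⁻¹)
    L + J ⇌ L.J, settled at all times (K4 = 9.4 M⁻¹)

Two times carried my reckoning. The making time, 5.28 h, was the charge of Z divided by the rate of J at [Z] as charged, with Z.L at its steady share for that [Z]. The loss time, 2.56 h, was the mean life of free J in a pseudo-first-order loss at that same [Z]. The making time was the longer, so I took their ratio, 48.5%, and called it the ceiling: the share of the charge at which J made and J lost balance with [Z] as charged, if I counted all J as free.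

Then I worked with the fraction of Z left. I took making and loss to go roughly with [Z], so I weighted the clock by the mean fraction left and let J approach the ceiling exponentially on that clock, in units of the loss time. In dawn the clock shrank to 2.15 h, giving 27.5%. In spring Z came in on average 0.750 h late, so the clock was 1.77 h, giving 24.2%. In dusk the tank sat at one fraction left, so the clock was 1.91 h, giving 20.7%. I committed to dawn.

The forecast also named dawn, with 24%, 26.5% and 19.3% for spring, dawn and dusk, noting that “Z stays low during feeding”; its dawn and dusk lay below mine.

The flask gave 24.0%, 27.4% and 19.2% for spring, dawn and dusk, so dawn came first. With the turning of Z and J into Z.J struck out, dawn ended at 38.3%. Dawn's J stood at 56.5% of the ceiling, and spring's at 49.5%.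

The neighbour fed like spring but with 17 mol% of L had a ceiling of 82.5%, and spring's share of that gave me 40.8%. The flask gave 36.7%.

(Its constants are made up; the result is computed.)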